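**Retrosynthetic overview**
- The strategy rests on ring A (the benzene ring). Its brominated carbons C4 and C7 flank the fusion carbons C3a and C7a and enclose the bare C5–C6 pair, while N1–C2–C3 of ring B (the five-membered ring) links C7a to C3a. C7≡C7a and C3a≡C4 can therefore be two bromoalkynes on a three-atom tether, with C5–C6 supplied by acetylene.
- Last disconnections: the C2–Br and C3–Br bonds (electrophilic bromination of N–H 4,7-dibromoindole), then N-detosylation and dehydrogenation back to 4,7-dibromo-1-tosylindoline.
- Key disconnection: a ruthenium-catalysed [2+2+2] cycloaddition cuts C3a–C7a, C4–C5 and C6–C7. This leads to an N-tosyl bromoynamide carrying a 4-bromobut-3-ynyl chain, plus acetylene.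
- The diyne is traced to but-3-yn-1-amine by N-tosylation, N-ethynylation with an alkynyliodonium salt, desilylation and twofold bromination of the alkyne termini.
- Ring order: rings A and B are formed together in the key step, and no ring is made before or after it.

Key step: step 5

Remark on the chemistry: the target has no stereocentre, so no step has to control configuration. Compound 1 is taken as the free base; its hydrochloride would need one more equivalent of Et3N in step 1.

Step 1
Reactants: 1 but-3-yn-1-amine; 2 4-methylbenzenesulfonyl chloride
Product: 3 N-(but-3-yn-1-yl)-4-methylbenzenesulfonamide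
Conditions: Et3N (1.5 equiv), CH2Cl2, 0 °C to rt
Reagents that add atoms: 4-methylbenzenesulfonyl chloride 2, Cc1ccc(cc1)S(=O)(=O)Cl
Why: N-Sulfonylation of a primary amine with a sulfonyl chloride is fast at 0 °C, Et3N takes up the HCl, and the terminal alkyne is inert under these conditions.

Step 2
Reactants: 3 N-(but-3-yn-1-yl)-4-methylbenzenesulfonamide; 4 phenyl[(trimethylsilyl)ethynyl]iodonium trifluoromethanesulfonate
Product: 6 N-(but-3-yn-1-yl)-4-methyl-N-[(trimethylsilyl)ethynyl]benzenesulfonamide, via potassium (but-3-yn-1-yl)(tosyl)amide 5 (not isolated)
Conditions: KN(SiMe3)2 (1.0 equiv), toluene, 0 °C; then 4 (1.1 equiv), 0 °C to rt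
Reagents that add atoms: phenyl[(trimethylsilyl)ethynyl]iodonium trifluoromethanesulfonate 4, C[Si](C)(C)C#C[I+]c1ccccc1.[O-]S(=O)(=O)C(F)(F)F
Why: N-Alkynylation of a sulfonamide anion with an alkynyl(phenyl)iodonium salt, established for N-(alkynyl)alkyl tosylamides: one equivalent of base removes only the far more acidic N–H, the anion 5 adds to the silicon-bearing alkyne carbon of 4, iodobenzene departs and a 1,2-shift in the alkylidene carbene delivers the ynamide, while the copper-free conditions keep the free alkyne terminus out of coupling reactions.

Step 3
Reactants: 6 N-(but-3-yn-1-yl)-4-methyl-N-[(trimethylsilyl)ethynyl]benzenesulfonamide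
Product: 7 N-(but-3-yn-1-yl)-N-ethynyl-4-methylbenzenesulfonamide
Conditions: Bu4NF (1.1 equiv), THF containing water, 0 °C
Reagents that add atoms: none
Why: Fluoride-induced protodesilylation of an alkynylsilane should be complete within minutes at 0 °C because the C(sp)–Si bond is the most fluoride-labile bond present, and N-sulfonyl ynamides are known to survive it.

Step 4
Reactants: 7 N-(but-3-yn-1-yl)-N-ethynyl-4-methylbenzenesulfonamide
Product: 10 N-(bromoethynyl)-N-(4-bromobut-3-yn-1-yl)-4-methylbenzenesulfonamide, via N-(bromoethynyl)-N-(but-3-yn-1-yl)-4-methylbenzenesulfonamide 8 (not isolated), via N-(4-bromobut-3-yn-1-yl)-N-ethynyl-4-methylbenzenesulfonamide 9 (not isolated)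
Conditions: NBS (2.3 equiv), AgNO3 (0.2 equiv), dry acetone, 0 °C to rt, dark; filtration through SiO2 to remove silver
Reagents that add atoms: N-bromosuccinimide, O=C1CCC(=O)N1Br
Why: Silver-catalysed electrophilic bromination of terminal alkynes through silver acetylides is established both for alkyl-substituted alkynes and for terminal N-sulfonyl ynamides, so both C(sp)–H bonds should be replaced in either order (through 8 or 9) while the neutral, dry and dark medium spares the acid-sensitive ynamide.

Step 5
Reactants: 10 N-(bromoethynyl)-N-(4-bromobut-3-yn-1-yl)-4-methylbenzenesulfonamide; 11 acetylene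
Product: 12 4,7-dibromo-1-tosylindoline
Conditions: Cp*RuCl(cod) (5 mol %), acetylene (1 atm), ClCH2CH2Cl, rt, 10 added over 3 h by syringe pump
Reagents that add atoms: acetylene 11, C#C
Why: Proposed new method: after loss of cod the divalent ruthenium fragment Cp*RuCl binds both triple bonds of 10 and couples them oxidatively to a bicyclic ruthenacyclopentadiene of tetravalent ruthenium, acetylene then coordinates and inserts, and reductive elimination releases the arene and returns the catalyst. Ring B (five-membered) closes in the oxidative coupling, an intramolecular alkyne–alkyne cyclometallation across the N1–C2–C3 tether that forms C3a–C7a, and ring A (six-membered) closes when the metallacycle takes up acetylene and eliminates, forming C4–C5 and C6–C7, so that ring A arises by an overall [2+2+2] cycloaddition. The closest known reaction types are the Cp*RuCl(cod)-catalysed cycloaddition of 1,6-diynes bearing halogen at the alkyne termini with acetylene, cycloadditions of yne-ynamides with the same catalyst, and the RhCl(PPh3)3-catalysed cyclotrimerization of N-ethynyl-N-(but-3-ynyl)sulfonamides to indolines; what has no precedent is a bromoynamide as one arm of the diyne. No stereocentre is created, and regiochemistry is fixed by the substrate, because each bromine sits on an outer diyne carbon and can only become a substituent of C4 or C7, and acetylene is symmetric. The selectivity needed is chemoselectivity for the cross-cycloaddition over metal insertion into the C(sp)–Br bonds and over self-oligomerization of 10: the Cp*RuCl fragment is known to leave haloalkyne C–X bonds intact, the three-atom tether makes the first coupling intramolecular, and the bromine-capped triple bonds of a second molecule of 10 are poor third partners next to unhindered acetylene, an advantage reinforced by acetylene saturation and slow addition of 10. The sulfonyl group damps the donor power of nitrogen, so the bromoynamide should behave as a moderately polarized internal alkyne and not as a keteniminium precursor.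

Step 6
Reactants: 12 4,7-dibromo-1-tosylindoline
Product: 13 4,7-dibromo-1-tosyl-1H-indole
Conditions: DDQ (2 equiv), PhCl, 110 °C
Reagents that add atoms: none
Why: Quinone dehydrogenation of an N-protected indoline (hydride abstraction followed by proton loss) is driven by aromatization of ring B, and since the aryl bromides, the sulfonamide and the tolyl methyl group are inert to DDQ the deactivated substrate can simply be heated until conversion is complete.

Step 7
Reactants: 13 4,7-dibromo-1-tosyl-1H-indole
Product: 14 4,7-dibromo-1H-indole
Conditions: Cs2CO3 (3 equiv), THF–MeOH 2:1, rt to 40 °C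
Reagents that add atoms: none
Why: Nucleophilic N-desulfonylation of an N-tosylindole: methoxide formed in equilibrium from Cs2CO3 and methanol attacks sulfur and expels the indolide, a leaving group improved by the two bromines and by relief of strain between the tosyl group and the C7 bromine, and this mild non-reducing method leaves all C–Br bonds intact.

Step 8
Reactants: 14 4,7-dibromo-1H-indole
Product: 16 2,3,4,7-tetrabromo-1H-indole, via 3,4,7-tribromo-1H-indole 15 (not isolated)
Conditions: NBS (2.1 equiv), dry DMF, 0 °C to rt, dark
Reagents that add atoms: N-bromosuccinimide, O=C1CCC(=O)N1Br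
Why: Electrophilic aromatic substitution of a free indole: the enamine-like C3 reacts first to give 15, the second equivalent then takes C2 as the only open position of ring B, and C5 and C6 stay untouched because ring A is deactivated by two bromines, in line with the established twofold bromination of N–H indoles to 2,3-dibromoindoles in DMF.

**Compound list**
1 | but-3-yn-1-amine | NCCC#C | starting material
2 | 4-methylbenzenesulfonyl chloride | Cc1ccc(cc1)S(=O)(=O)Cl | starting material
3 | N-(but-3-yn-1-yl)-4-methylbenzenesulfonamide | Cc1ccc(cc1)S(=O)(=O)NCCC#C | intermediate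
4 | phenyl[(trimethylsilyl)ethynyl]iodonium trifluoromethanesulfonate | C[Si](C)(C)C#C[I+]c1ccccc1.[O-]S(=O)(=O)C(F)(F)F | starting material
5 | potassium (but-3-yn-1-yl)(tosyl)amide | Cc1ccc(cc1)S(=O)(=O)[N-]CCC#C.[K+] | intermediate (not isolated)
6 | N-(but-3-yn-1-yl)-4-methyl-N-[(trimethylsilyl)ethynyl]benzenesulfonamide | Cc1ccc(cc1)S(=O)(=O)N(C#C[Si](C)(C)C)CCC#C | intermediate
7 | N-(but-3-yn-1-yl)-N-ethynyl-4-methylbenzenesulfonamide | Cc1ccc(cc1)S(=O)(=O)N(C#C)CCC#C | intermediate
8 | N-(bromoethynyl)-N-(but-3-yn-1-yl)-4-methylbenzenesulfonamide | Cc1ccc(cc1)S(=O)(=O)N(C#CBr)CCC#C | intermediate (not isolated)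
9 | N-(4-bromobut-3-yn-1-yl)-N-ethynyl-4-methylbenzenesulfonamide | Cc1ccc(cc1)S(=O)(=O)N(C#C)CCC#CBr | intermediate (not isolated)
10 | N-(bromoethynyl)-N-(4-bromobut-3-yn-1-yl)-4-methylbenzenesulfonamide | Cc1ccc(cc1)S(=O)(=O)N(C#CBr)CCC#CBr | intermediate
11 | acetylene | C#C | starting material
12 | 4,7-dibromo-1-tosylindoline | Cc1ccc(cc1)S(=O)(=O)N1CCc2c(Br)ccc(Br)c12 | intermediate
13 | 4,7-dibromo-1-tosyl-1H-indole | Cc1ccc(cc1)S(=O)(=O)n1ccc2c(Br)ccc(Br)c12 | intermediate
14 | 4,7-dibromo-1H-indole | Brc1ccc(Br)c2[nH]ccc12 | intermediate
15 | 3,4,7-tribromo-1H-indole | Brc1c[nH]c2c(Br)ccc(Br)c12 | intermediate (not isolated)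
16 | 2,3,4,7-tetrabromo-1H-indole | Brc1[nH]c2c(Br)ccc(Br)c2c1Br | target

Total step count: 8. Longest linear sequence: 8 steps (from 1 to 16).

**Steps most likely to fail**

Step 5 (Proposed new method).
- What may go wrong: ruthenium may insert into a C(sp)–Br bond, a bromine may shift to give a vinylidene, the polarized bromoynamide may deactivate the catalyst, or the diyne may oligomerize faster than it takes up acetylene.
- Fallback: this uses known chemistry only. It masks both bromines as silicon while the rings are built and installs them afterwards. It sets out from 6 and comes back to the route at 12.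
- The free alkyne terminus of 6 is deprotonated (n-BuLi, THF, −78 °C) to lithium 4-{tosyl[(trimethylsilyl)ethynyl]amino}but-1-yn-1-ide F1.
- Quenching with Me3SiCl gives 4-methyl-N-[4-(trimethylsilyl)but-3-yn-1-yl]-N-[(trimethylsilyl)ethynyl]benzenesulfonamide F2.
- This diyne and acetylene 11 are cyclotrimerized with RhCl(PPh3)3 in toluene under 1 atm of acetylene, the established rhodium route from ynamide diynes to indolines. The product should be 1-tosyl-4,7-bis(trimethylsilyl)indoline F3.
- Ipso-bromodesilylation with Br2 (2.1 equiv, CH2Cl2, 0 °C) should replace first the strained silyl group at C7, ortho to nitrogen, to give 7-bromo-1-tosyl-4-(trimethylsilyl)indoline F4. It should then replace the one at C4, which gives 12.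

Step 6.
- What may go wrong: hydride abstraction from a substrate deactivated by two bromines and an N-sulfonyl group may be too slow. Long heating would then bring incomplete conversion or decomposition.
- Fallback: oxidation is replaced by a base-induced 1,2-elimination. It sets out from 12 and comes back at 14, so step 7 is skipped as well.
- KOtBu (2.5 equiv) in THF at 0 °C to rt removes a proton from C2 and expels toluenesulfinate from N1 to give 4,7-dibromo-3H-indole F5, which tautomerizes to 14.
- DMSO and heating are avoided so that dehydrobromination of ring A towards an aryne stays slow.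

Step 4.
- What may go wrong: electrophilic bromine may add across the electron-rich ynamide triple bond, or silver-assisted hydration may turn it into an N-acylsulfonamide, before the terminal C–H bond is substituted.
- Fallback: the bromoynamide is built under anionic conditions from a dichloroenamide. It sets out from 3 and comes back at 10, replacing steps 2 to 4.
- Compound 3 is condensed with trichloroethene (Cs2CO3, DMF, 50 °C) to (E)-N-(but-3-yn-1-yl)-N-(1,2-dichlorovinyl)-4-methylbenzenesulfonamide F6.
- PhLi (3.2 equiv, THF, −78 °C) deprotonates the alkyne, eliminates HCl and exchanges the remaining chlorine for lithium. This gives N-(4-lithiobut-3-yn-1-yl)-N-(lithioethynyl)-4-methylbenzenesulfonamide F7.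
- Quenching at −78 °C with BrCl2C–CCl2Br (2.2 equiv), a bromine donor that does not add to triple bonds, gives 10.

**Further compounds**
F1 | step 5 | lithium 4-{tosyl[(trimethylsilyl)ethynyl]amino}but-1-yn-1-ide | [Li]C#CCCN(C#C[Si](C)(C)C)S(=O)(=O)c1ccc(C)cc1
F2 | step 5 | 4-methyl-N-[4-(trimethylsilyl)but-3-yn-1-yl]-N-[(trimethylsilyl)ethynyl]benzenesulfonamide | Cc1ccc(cc1)S(=O)(=O)N(C#C[Si](C)(C)C)CCC#C[Si](C)(C)C
F3 | step 5 | 1-tosyl-4,7-bis(trimethylsilyl)indoline | Cc1ccc(cc1)S(=O)(=O)N1CCc2c([Si](C)(C)C)ccc([Si](C)(C)C)c12
F4 | step 5 | 7-bromo-1-tosyl-4-(trimethylsilyl)indoline | Cc1ccc(cc1)S(=O)(=O)N1CCc2c([Si](C)(C)C)ccc(Br)c12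
F5 | step 6 | 4,7-dibromo-3H-indole | Brc1ccc(Br)c2c1CC=N2
F6 | step 4 | (E)-N-(but-3-yn-1-yl)-N-(1,2-dichlorovinyl)-4-methylbenzenesulfonamide | Cl/C=C(/Cl)N(CCC#C)S(=O)(=O)c1ccc(C)cc1
F7 | step 4 | N-(4-lithiobut-3-yn-1-yl)-N-(lithioethynyl)-4-methylbenzenesulfonamide | [Li]C#CCCN(C#C[Li])S(=O)(=O)c1ccc(C)cc1
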